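The constants were drawn at random within sensible limits; the run is a simulation.

Count the added ligand against the catalyst first, because the flask charges them equimolar: the catalyst, 1 mol% of the substrate, is 2.00 mM, and the ligand is 2.0 mM.

substrate 0.20 M; partner 1.00 equiv; free catalyst 1 mol%; added ligand 2.0 mM

    catalyst intermediate B ⇌ released group + catalyst intermediate C (K1 = 8.0 M, k1 = 3.6 s⁻¹)
    free catalyst + added ligand ⇌ idle complex (K2 = 3300 M⁻¹, k2 = 11 M⁻¹ s⁻¹)
    partner + catalyst intermediate A ⇌ catalyst intermediate B (K3 = 0.60 M⁻¹, k3 = 120 M⁻¹ s⁻¹)
    catalyst intermediate C ⇌ free catalyst + target (K4 = 0.16 M, k4 = 170 s⁻¹)
    substrate + free catalyst ⇌ catalyst intermediate A (K5 = 1.4 M⁻¹, k5 = 10 M⁻¹ s⁻¹)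

- the form that holds most of the catalyst when 20% of the substrate are converted (free catalyst / catalyst intermediate C / catalyst intermediate A / catalyst intermediate B / idle complex)
- its share of the catalyst then
- apparent order in free catalyst when 20% of the substrate are converted (percent change of the rate of making target for one percent more free catalyst charged)
- factor on the rate of making target when 20% of the substrate are converted if partner is charged twice over

The bench rule says one ligand takes out one catalyst, and by that rule equal charges put the whole catalyst in the idle complex. We test that rule with a ratio of given numbers. The binding constant times the ligand charge is 6.60, which is strong but not overwhelming, so the rule stops working here and the balance has to be reckoned.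

Time comes first. At the start, substrate takes free catalyst 91 times faster than ligand does, forward steps alone. With free catalyst taken equal to the ligand and the back step left out, the forward binding rate integrates in closed form, where k is the binding rate constant:

c(added ligand) = c(charged) / (1 + k·c(charged)·t)

The denominator reaches 2 at the binding time

t(bind) = 1 / (k·c(charged)) = 0.758 min

We look at 12.9 min, far later than that, so we treat binding as equilibrated.

Now the balance. Let w be the working share, the fraction of charged catalyst outside the idle complex once binding has equilibrated. Of that working catalyst, a fraction f is free. Counting free catalyst, intermediate A and intermediate B at the charged concentrations, and leaving intermediate C out, gives f = 0.761. Because the charges are equal, the free ligand is also the fraction w of its charge. The binding equilibrium, with K its constant, then reads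

n·w·w + w = 1, with n = K·c(charged)·f = 5.02

This gives w = 35.8%, so we commit to the idle complex, an off-cycle reservoir, holding 64.2% of the catalyst.

The forecast names the idle complex at 62%, a little below our share. It gives an order in free catalyst of 1.6, since “extra catalyst escapes the equimolar ligand disproportionately”, and a factor of 2.2 for twice the partner.

The simulation gives the idle complex at 62.6%, an order of 1.6 and a factor of 2.20. Free catalyst stands at 25.2% at that moment. The catalyst outside the idle complex comes to 37.4%, against our working share of 35.8%. For the flask with twice the free catalyst and the same ligand, we count w on the ligand charge, so the idle complex is 2 − w and the free ligand is w − 1: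

n·w·w + (1 − n)·w = 2

Taking the rate as proportional to working catalyst, this gives a factor of 3.21. The simulation with the free catalyst charged twice over gives a factor of 3.11 on the rate.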